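The strategy disconnects the two salicylate C–O bonds, C2–O of ring B and C2–O of ring C. The tridepside is therefore built from plain 4-hydroxy-2-methylbenzoyl units and oxygenated last. The feature exploited: in rings B and C the carbonyl-bearing C1 lies between C6–CH3 and C2–H, so each ester carbonyl can guide a metal to one C–H only. C1 of ring A (C2–OCH3, C6–CH3) has no ortho C–H. One ruthenium-catalysed operation forms both C–O bonds. The precursor is the bis-deoxy tridepside with ring C as its 4-nitrobenzyl ester. Its ring A 4-OH is free and is masked in the flask as an electron-poor trifluoroacetate.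

Key step: step 9

Design remarks:
- Ring A is the 4-hydroxy-2-methoxy-6-methylbenzoyl unit. The methyl ether sits on the oxygen next to the carbonyl, and the para oxygen needs the temporary group.
- No benzyl-type ether is carried into the oxidation. Hot TFA with persulfate would cleave or oxidise it. A 2,4-dialkoxy ring A would also be the most oxidisable ring and the best acylium precursor for rupture of the A–B ester.
- The ring C carboxyl is carried as an ester. A free acid in TFAA becomes a mixed anhydride, which is an acylating agent and a poor donor. The 4-nitrobenzyl group resists acidolysis and benzylic oxidation and leaves by neutral hydrogenolysis.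
- Ring B enters as an aldehyde, a latent carboxyl that needs no protecting group.
- The target has no stereocenter.

Assumption: the three phenolic building blocks used as starting materials are taken as catalogue chemicals; the ring A aldehyde is otherwise one Vilsmeier formylation away from orcinol.

Step 1
Reactants: 1 2,4-dihydroxy-6-methylbenzaldehyde
Product: 2 2-hydroxy-4-[(4-methoxybenzyl)oxy]-6-methylbenzaldehyde
Conditions: 4-methoxybenzyl chloride (1.05 equiv), K2CO3 (1.0 equiv), acetone, reflux
Reagents that add atoms: 4-methoxybenzyl chloride, COc1ccc(CCl)cc1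
Why: Williamson ether synthesis should occur at O4 only, because the C2–OH is held in a hydrogen bond to the neighbouring formyl group and one equivalent of base engages the freer, more acidic 4-OH.

Step 2
Reactants: 2 2-hydroxy-4-[(4-methoxybenzyl)oxy]-6-methylbenzaldehyde
Product: 3 2-methoxy-4-[(4-methoxybenzyl)oxy]-6-methylbenzaldehyde
Conditions: MeI (1.5 equiv), K2CO3 (2 equiv), DMF, rt to 40 °C
Reagents that add atoms: iodomethane, CI
Why: Williamson methylation of the remaining chelated phenol proceeds in a dipolar aprotic solvent with excess MeI, and 2 offers no other site for alkylation.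

Step 3
Reactants: 3 2-methoxy-4-[(4-methoxybenzyl)oxy]-6-methylbenzaldehyde
Product: 4 2-methoxy-4-[(4-methoxybenzyl)oxy]-6-methylbenzoic acid (ring A acid)
Conditions: NaClO2, NaH2PO4, 2-methyl-2-butene (excess), t-BuOH/THF/H2O, rt
Reagents that add atoms: sodium chlorite, [Na+].[O-]Cl=O
Why: Pinnick oxidation turns hindered aryl aldehydes into acids in a mild buffer that leaves both aryl ethers alone, while the alkene traps hypochlorous acid before it can chlorinate the electron-rich rings.

Step 4
Reactants: 4 2-methoxy-4-[(4-methoxybenzyl)oxy]-6-methylbenzoic acid; 5 4-hydroxy-2-methylbenzaldehyde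
Product: 6 4-formyl-3-methylphenyl 2-methoxy-4-[(4-methoxybenzyl)oxy]-6-methylbenzoate (A–B aldehyde)
Conditions: DCC (1.1 equiv), DMAP (0.2 equiv), CH2Cl2, 0 °C to rt
Reagents that add atoms: none
Why: Steglich esterification is a standard way to depside esters, and 5 has a single nucleophilic site while its formyl group stands in for the ring B carboxyl.

Step 5
Reactants: 6 4-formyl-3-methylphenyl 2-methoxy-4-[(4-methoxybenzyl)oxy]-6-methylbenzoate
Product: 7 4-({2-methoxy-4-[(4-methoxybenzyl)oxy]-6-methylbenzoyl}oxy)-2-methylbenzoic acid (A–B acid)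
Conditions: NaClO2, NaH2PO4, 2-methyl-2-butene (excess), t-BuOH/THF/H2O, rt
Reagents that add atoms: sodium chlorite, [Na+].[O-]Cl=O
Why: Pinnick oxidation at about pH 4 unmasks the ring B carboxyl without hydrolysing the doubly ortho-shielded aryl ester.

Step 6
Reactants: 8 4-hydroxy-2-methylbenzoic acid
Product: 9 4-nitrobenzyl 4-hydroxy-2-methylbenzoate
Conditions: 4-nitrobenzyl bromide (1.0 equiv), KHCO3 (1.1 equiv), DMF, rt
Reagents that add atoms: 4-nitrobenzyl bromide, O=[N+]([O-])c1ccc(CBr)cc1
Why: SN2 alkylation of the carboxylate is chemoselective because hydrogen carbonate deprotonates the acid but not the phenol, which stays free for the next coupling.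

Step 7
Reactants: 7 4-({2-methoxy-4-[(4-methoxybenzyl)oxy]-6-methylbenzoyl}oxy)-2-methylbenzoic acid; 9 4-nitrobenzyl 4-hydroxy-2-methylbenzoate
Product: 10 4-nitrobenzyl 4-{[4-({2-methoxy-4-[(4-methoxybenzyl)oxy]-6-methylbenzoyl}oxy)-2-methylbenzoyl]oxy}-2-methylbenzoate (protected bis-deoxy tridepside)
Conditions: DCC (1.1 equiv), DMAP (0.1 equiv), CH2Cl2, 0 °C to rt
Reagents that add atoms: none
Why: Steglich esterification joins the only free acid to the only free phenol, and the existing A–B ester is protected from acyl transfer by its two ortho substituents.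

Step 8
Reactants: 10 protected bis-deoxy tridepside
Product: 11 4-nitrobenzyl 4-({4-[(4-hydroxy-2-methoxy-6-methylbenzoyl)oxy]-2-methylbenzoyl}oxy)-2-methylbenzoate (bis-deoxy tridepside, precursor of the key step)
Conditions: TFA/CH2Cl2 (1:4), Et3SiH (3 equiv), 0 °C; evaporate
Reagents that add atoms: none
Why: Acidolysis of the 4-methoxybenzyl aryl ether is an SN1-type deprotection in which the silane reduces the benzylic cation at once, and the three esters and the nitro group tolerate cold dilute TFA.

Step 9
Reactants: 11 bis-deoxy tridepside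
Product: 14 4-nitrobenzyl umbilicarate, via ring A trifluoroacetate 12 (not isolated), via tris(trifluoroacetate) 13 (not isolated)
Conditions: TFA/TFAA (3:1), rt, 30 min; then [RuCl2(p-cymene)]2 (10 mol %), K2S2O8 (3 equiv), 80 °C, sealed tube; then evaporate, THF/H2O, rt
Reagents that add atoms: trifluoroacetic acid, OC(=O)C(F)(F)F (supplies both new phenol oxygens); trifluoroacetic anhydride, O=C(OC(=O)C(F)(F)F)C(F)(F)F (acyl groups of 12 and 13 only, lost on hydrolysis)
Why: Proposed new method: once TFAA has capped the ring A phenol as the electron-poor ester 12, a cationic trifluoroacetate complex of divalent ruthenium binds the carbonyl oxygen of the ring C alkyl ester and of the ring B aryl ester and cleaves the adjacent C2–H by carboxylate-assisted metalation, giving five-membered ruthenacycles. Persulfate raises each ruthenacycle to tetravalent ruthenium, C–O reductive elimination with trifluoroacetate gives the aryl trifluoroacetates of 13, and water then frees all three phenols. The closest known reaction type is the ruthenium-catalysed ortho C–H hydroxylation of alkyl benzoates in TFA/TFAA; new here are an aryl (depside) ester as directing group and two oxygenations in one substrate. No ring is closed and no stereocenter is formed. The step needs site selectivity for C2–H of rings B and C, which the substrate secures because C6 of each ring carries CH3 and both ortho positions of ring A C1 are substituted, so each benzoyl carbonyl meets at most one ortho C–H and a second directed oxygenation is impossible. Chemoselectivity is helped by the acyloxy and nitro groups, which make every ring a poor partner for undirected persulfate oxidation and disfavour the acylium pathway that would break the depside links.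

Step 10
Reactants: 14 4-nitrobenzyl umbilicarate
Product: 16 umbilicaric acid, via 4-aminobenzyl umbilicarate 15 (not isolated)
Conditions: H2 (1 atm), 10 % Pd/C, EtOAc/THF, rt; filter, wash with cold 1 M HCl
Reagents that add atoms: none
Why: Catalytic hydrogenation reduces the nitro group and then hydrogenolyses the benzylic C–O bond under neutral, alcohol-free conditions that leave both depside esters, the phenols and the decarboxylation-prone salicylic acid untouched.

Compound list
1 | 2,4-dihydroxy-6-methylbenzaldehyde | Cc1cc(O)cc(O)c1C=O | starting material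
2 | 2-hydroxy-4-[(4-methoxybenzyl)oxy]-6-methylbenzaldehyde | Cc1cc(OCc2ccc(OC)cc2)cc(O)c1C=O | intermediate
3 | 2-methoxy-4-[(4-methoxybenzyl)oxy]-6-methylbenzaldehyde | COc1cc(OCc2ccc(OC)cc2)cc(C)c1C=O | intermediate
4 | 2-methoxy-4-[(4-methoxybenzyl)oxy]-6-methylbenzoic acid | COc1cc(OCc2ccc(OC)cc2)cc(C)c1C(=O)O | intermediate
5 | 4-hydroxy-2-methylbenzaldehyde | Cc1cc(O)ccc1C=O | starting material
6 | 4-formyl-3-methylphenyl 2-methoxy-4-[(4-methoxybenzyl)oxy]-6-methylbenzoate | COc1cc(OCc2ccc(OC)cc2)cc(C)c1C(=O)Oc1ccc(C=O)c(C)c1 | intermediate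
7 | 4-({2-methoxy-4-[(4-methoxybenzyl)oxy]-6-methylbenzoyl}oxy)-2-methylbenzoic acid | COc1cc(OCc2ccc(OC)cc2)cc(C)c1C(=O)Oc1ccc(C(=O)O)c(C)c1 | intermediate
8 | 4-hydroxy-2-methylbenzoic acid | Cc1cc(O)ccc1C(=O)O | starting material
9 | 4-nitrobenzyl 4-hydroxy-2-methylbenzoate | Cc1cc(O)ccc1C(=O)OCc1ccc(cc1)[N+](=O)[O-] | intermediate
10 | 4-nitrobenzyl 4-{[4-({2-methoxy-4-[(4-methoxybenzyl)oxy]-6-methylbenzoyl}oxy)-2-methylbenzoyl]oxy}-2-methylbenzoate | COc1cc(OCc2ccc(OC)cc2)cc(C)c1C(=O)Oc1ccc(C(=O)Oc2ccc(C(=O)OCc3ccc(cc3)[N+](=O)[O-])c(C)c2)c(C)c1 | intermediate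
11 | 4-nitrobenzyl 4-({4-[(4-hydroxy-2-methoxy-6-methylbenzoyl)oxy]-2-methylbenzoyl}oxy)-2-methylbenzoate | COc1cc(O)cc(C)c1C(=O)Oc1ccc(C(=O)Oc2ccc(C(=O)OCc3ccc(cc3)[N+](=O)[O-])c(C)c2)c(C)c1 | intermediate
12 | ring A 4-O-trifluoroacetate of 11 (not isolated) | COc1cc(OC(=O)C(F)(F)F)cc(C)c1C(=O)Oc1ccc(C(=O)Oc2ccc(C(=O)OCc3ccc(cc3)[N+](=O)[O-])c(C)c2)c(C)c1 | intermediate
13 | tris(trifluoroacetate) of 14 at ring A O4, ring B O2 and ring C O2 (not isolated) | COc1cc(OC(=O)C(F)(F)F)cc(C)c1C(=O)Oc1cc(C)c(C(=O)Oc2cc(C)c(C(=O)OCc3ccc(cc3)[N+](=O)[O-])c(OC(=O)C(F)(F)F)c2)c(OC(=O)C(F)(F)F)c1 | intermediate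
14 | 4-nitrobenzyl umbilicarate, i.e. 4-nitrobenzyl 2-hydroxy-4-({2-hydroxy-4-[(4-hydroxy-2-methoxy-6-methylbenzoyl)oxy]-6-methylbenzoyl}oxy)-6-methylbenzoate | COc1cc(O)cc(C)c1C(=O)Oc1cc(C)c(C(=O)Oc2cc(C)c(C(=O)OCc3ccc(cc3)[N+](=O)[O-])c(O)c2)c(O)c1 | intermediate
15 | 4-aminobenzyl umbilicarate (not isolated) | COc1cc(O)cc(C)c1C(=O)Oc1cc(C)c(C(=O)Oc2cc(C)c(C(=O)OCc3ccc(N)cc3)c(O)c2)c(O)c1 | intermediate
16 | umbilicaric acid | COc1cc(O)cc(C)c1C(=O)Oc1cc(C)c(C(=O)Oc2cc(C)c(C(=O)O)c(O)c2)c(O)c1 | target

Total step count: 10
Longest linear sequence: 9 (steps 1 to 5, then 7 to 10; step 6 is the side branch)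

Steps most likely to fail

1. Step 9.
- What may go wrong:
  - The twisted, weakly basic aryl ester carbonyl may bind ruthenium too poorly, so ring B stays unoxidised.
  - Metalation may occur on the phenol side of an ester through a six-membered chelate at C3 of ring B or C.
  - Acid-promoted acyl exchange may occur at the depside links.
  - Ring A may suffer undirected oxidation.
- Fallback (known chemistry, sets out from 4 and 1, returns at 14): the oxygen atoms are brought in with the building blocks. Acid 4 is esterified (DCC, DMAP) at the free 4-OH of aldehyde 1, whose chelated 2-OH does not react, to give 4-formyl-3-hydroxy-5-methylphenyl 2-methoxy-4-[(4-methoxybenzyl)oxy]-6-methylbenzoate F1. Pinnick oxidation gives the corresponding salicylic acid F2. Commercial orsellinic acid is alkylated with 4-nitrobenzyl bromide and KHCO3 to 4-nitrobenzyl orsellinate F3. DCC coupling of F2 with the 4-OH of F3 gives the ring A 4-O-(4-methoxybenzyl) ether of 4-nitrobenzyl umbilicarate F4. TFA with Et3SiH removes the ether and the route is rejoined at 14.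

2. Step 4.
- What may go wrong: acyl transfer from the doubly ortho-substituted activated acid to the electron-poor phenol may be slow, so oxygen-to-nitrogen acyl migration within the carbodiimide adduct takes over.
- Fallback (sets out from 4, returns at 6): the acid is converted under neutral conditions with 1-chloro-N,N,2-trimethylprop-1-en-1-amine into the isolated 2-methoxy-4-[(4-methoxybenzyl)oxy]-6-methylbenzoyl chloride F5. This is the smallest possible acyl donor. It is added to phenol 5 and Et3N in CH2Cl2 to give 6.

3. Step 8.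
- What may go wrong: the freed, nucleophilic ring A may be re-alkylated by the 4-methoxybenzyl cation, or acidolysis of the A–B ester may begin while ring A still carries two donor oxygens.
- Fallback (sets out from 10, returns at 11): oxidative instead of acidic cleavage, with DDQ in CH2Cl2 and pH 7 buffer. Benzylic hydride abstraction gives an oxocarbenium ion that water intercepts, so no alkylating cation and no strong acid are present. The group leaves as an aldehyde and 11 is obtained directly.

Further compounds
F1 | step 9 | 4-formyl-3-hydroxy-5-methylphenyl 2-methoxy-4-[(4-methoxybenzyl)oxy]-6-methylbenzoate | COc1cc(OCc2ccc(OC)cc2)cc(C)c1C(=O)Oc1cc(C)c(C=O)c(O)c1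
F2 | step 9 | 2-hydroxy-4-({2-methoxy-4-[(4-methoxybenzyl)oxy]-6-methylbenzoyl}oxy)-6-methylbenzoic acid | COc1cc(OCc2ccc(OC)cc2)cc(C)c1C(=O)Oc1cc(C)c(C(=O)O)c(O)c1
F3 | step 9 | 4-nitrobenzyl 2,4-dihydroxy-6-methylbenzoate (4-nitrobenzyl orsellinate) | Cc1cc(O)cc(O)c1C(=O)OCc1ccc(cc1)[N+](=O)[O-]
F4 | step 9 | 4-nitrobenzyl umbilicarate ring A 4-O-(4-methoxybenzyl) ether | COc1cc(OCc2ccc(OC)cc2)cc(C)c1C(=O)Oc1cc(C)c(C(=O)Oc2cc(C)c(C(=O)OCc3ccc(cc3)[N+](=O)[O-])c(O)c2)c(O)c1
F5 | step 4 | 2-methoxy-4-[(4-methoxybenzyl)oxy]-6-methylbenzoyl chloride | COc1cc(OCc2ccc(OC)cc2)cc(C)c1C(=O)Cl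
F0 | step 8 | none | none
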